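The ring is disconnected at the C5–O bond. In shikimate numbering the ester carbon C7 (on C1) and O5 sit 1,3 to each other across C6 of the cyclohexene ring, so a carboxyl on a still-sp3 C1 can be looped onto C5 as a γ-lactone. Iodolactonisation of (R)-cyclohex-3-ene-1-carboxylic acid, an unfunctionalised acid whose only stereocentre is C1, forms the C5–O and C4–I bonds and the bridged 6-oxabicyclo[3.2.1]octanone in one operation, copying the C1 configuration onto C5. The tether is later cut and C1 flattened to the enoate; O5 is acylated first and then steers the C3/C4 dihydroxylation.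

Key step: step 1

Remarks on the chemistry (assumptions):
- Shikimate numbering is used for every carbocycle: C1 carries the carboxyl carbon C7, C2 is the future =CH, C3–C5 are the oxygenated carbons, C6 is the CH2. In the bicyclic lactones, locants 1–5 coincide with it and C8 is C6.
- The target is read as the (3R,4S,5R) triester (O3 and O4 cis, O5 trans to both) carrying an (R)-2-methylbutanoyl group on O5.
- Acids 1 and 7 are taken as purchasable single enantiomers. (R)-1 is the correct antipode: the lactone oxygen is delivered cis to C7, and the CIP ranking at C5 (O > C4 > C6 > H) is the same in 2 and in 13, so (5R) in 2 is (5R) in 13.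

Step 1
Reactants: 1 (R)-cyclohex-3-ene-1-carboxylic acid
Product: 2 (1R,4R,5R)-4-iodo-6-oxabicyclo[3.2.1]octan-7-one
Conditions: I2, KI, NaHCO3, H2O, 0 °C to rt, dark
Reagents that add atoms: iodine, II
Why: Iodolactonisation (halolactonisation of a γ,δ-unsaturated acid): iodine adds reversibly to either face of the C4=C5 alkene, and only the iodonium ion on the face opposite the carboxylate can be opened, by backside attack of the carboxylate oxygen at C5. The lactone ring O–C7–C1–C6–C5 closes in the 5-exo mode (C4 stays outside the new ring), which gives the bridged 6-oxabicyclo[3.2.1]octan-7-one. C5 is controlled by C1, because the one-carbon link C6 lets the axial carboxylate reach only the alkene face on its own side, so O5 is necessarily cis to C7; C4 is controlled by the anti addition, which places iodine trans to O5 and diaxial with it. The selectivity needed is γ- over δ-lactone closure (attack at C5 and not at C4), secured kinetically by the short 1,3-diaxial reach to C5 under buffered aqueous conditions in which the closure is not reversed. C1 is not enolised by NaHCO3, so the enantiopurity of 1 should be carried over unchanged.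

Step 2
Reactants: 2 (1R,4R,5R)-4-iodo-6-oxabicyclo[3.2.1]octan-7-one
Product: 3 (1R,5R)-6-oxabicyclo[3.2.1]oct-3-en-7-one
Conditions: DBU, toluene, 90 °C
Reagents that add atoms: none
Why: E2 dehydroiodination, in which the axial C4 iodide has an antiperiplanar hydrogen only at C3 (the C5 hydrogen is syn and at a bridgehead), so the amidine base should give the C3=C4 alkene without touching C1 or C5.

Step 3
Reactants: 3 (1R,5R)-6-oxabicyclo[3.2.1]oct-3-en-7-one
Product: 4 (1R,2S,5R)-2-bromo-6-oxabicyclo[3.2.1]oct-3-en-7-one
Conditions: NBS, AIBN (cat.), PhCF3, reflux; used crude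
Reagents that add atoms: N-bromosuccinimide, O=C1CCC(=O)N1Br
Why: Wohl–Ziegler radical allylic bromination, in which the only allylic hydrogens that can overlap with the alkene are those on C2 (the C5 hydrogen is a bridgehead acyloxy-bearing C–H) and bromine should be delivered on the face away from the lactone bridge, while neither the end of the allyl radical that takes up bromine nor the new C–Br configuration matters because both are erased in step 4.

Step 4
Reactants: 4 (1R,2S,5R)-2-bromo-6-oxabicyclo[3.2.1]oct-3-en-7-one
Product: 6 methyl (5R)-5-hydroxycyclohexa-1,3-diene-1-carboxylate, via bromo hydroxy ester 5 (not isolated)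
Conditions: NaOMe (1.2 equiv), MeOH, −10 °C to rt; AcOH quench
Reagents that add atoms: sodium methoxide, [Na+].[O-]C
Why: Lactone methanolysis (transesterification) frees O5 and turns H1 into an ester α-hydrogen, and E1cB loss of bromide from the ester enolate should then give the conjugated 1,3-dienoate, with C5 untouched and any allylically transposed bromide converging on the same dienol by the vinylogous elimination.

Step 5
Reactants: 6 methyl (5R)-5-hydroxycyclohexa-1,3-diene-1-carboxylate; 7 (R)-2-methylbutanoic acid
Product: 9 methyl (5R)-5-{[(2R)-2-methylbutanoyl]oxy}cyclohexa-1,3-diene-1-carboxylate, via (R)-2-methylbutanoic anhydride 8 (not isolated)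
Conditions: 7 (2.2 equiv), DCC (1.1 equiv), CH2Cl2, 0 °C; then 6, pyridine, DMAP (cat.), 0 °C
Reagents that add atoms: none
Why: DMAP-catalysed acyl transfer from the preformed symmetric anhydride to the only hydroxyl (O5), under conditions mild enough to avoid base-induced loss of the C5 oxygen with aromatisation and enolisation of the α-stereocentre of the acyl group.

Step 6
Reactants: 9 methyl (5R)-5-{[(2R)-2-methylbutanoyl]oxy}cyclohexa-1,3-diene-1-carboxylate
Product: 10 methyl (3R,4R,5R)-3,4-dihydroxy-5-{[(2R)-2-methylbutanoyl]oxy}cyclohex-1-ene-1-carboxylate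
Conditions: OsO4 (cat.), NMO (1.1 equiv), acetone/H2O, 0 °C to rt; Na2SO3 quench
Reagents that add atoms: osmium tetroxide, O=[Os](=O)(=O)=O; N-methylmorpholine N-oxide, C[N+]1([O-])CCOCC1; water, O
Why: Upjohn syn-dihydroxylation, in which OsO4 should take the electron-richer γ,δ C3=C4 bond in preference to the ester-conjugated C1=C2 bond and approach anti to the allylic C5 acyloxy group, so that O3 and O4 are set cis to each other and trans to O5.

Step 7
Reactants: 10 methyl (3R,4R,5R)-3,4-dihydroxy-5-{[(2R)-2-methylbutanoyl]oxy}cyclohex-1-ene-1-carboxylate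
Product: 12 methyl (3R,4S,5R)-3-acetoxy-4-hydroxy-5-{[(2R)-2-methylbutanoyl]oxy}cyclohex-1-ene-1-carboxylate, via cyclic orthoacetate 11 (not isolated)
Conditions: MeC(OMe)3, CSA (cat.), CH2Cl2, rt; then AcOH/H2O 4:1, rt
Reagents that add atoms: trimethyl orthoacetate, COC(C)(OC)OC; water, O
Why: Cyclic orthoester formation on the cis-diol followed by mild acid hydrolysis, in which the hemi-orthoester should collapse under stereoelectronic control to the ester on the pseudoaxial allylic O3 and the free equatorial O4 hydroxyl (axial-ester rule for cis-diol orthoesters), with no stereocentre changed.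

Step 8
Reactants: 12 methyl (3R,4S,5R)-3-acetoxy-4-hydroxy-5-{[(2R)-2-methylbutanoyl]oxy}cyclohex-1-ene-1-carboxylate
Product: 13 methyl (3R,4S,5R)-3-acetoxy-5-{[(2R)-2-methylbutanoyl]oxy}-4-(propanoyloxy)cyclohex-1-ene-1-carboxylate
Conditions: (EtCO)2O, pyridine, DMAP (cat.), CH2Cl2, 0 °C
Reagents that add atoms: propanoic anhydride, CCC(=O)OC(=O)CC
Why: DMAP-catalysed acylation of the one remaining secondary hydroxyl (O4) at low temperature, which should be faster than O3-to-O4 acetyl migration and touches no stereocentre.

Compound list
1 | (R)-cyclohex-3-ene-1-carboxylic acid | OC(=O)[C@H]1CC=CCC1 | starting material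
2 | (1R,4R,5R)-4-iodo-6-oxabicyclo[3.2.1]octan-7-one (I trans to the lactone oxygen) | O=C1O[C@@H]2C[C@H]1CC[C@H]2I | intermediate
3 | (1R,5R)-6-oxabicyclo[3.2.1]oct-3-en-7-one | O=C1O[C@@H]2C[C@H]1CC=C2 | intermediate
4 | (1R,2S,5R)-2-bromo-6-oxabicyclo[3.2.1]oct-3-en-7-one (Br anti to the lactone bridge) | O=C1O[C@@H]2C[C@H]1[C@@H](Br)C=C2 | intermediate
5 | methyl (1R,2S,5R)-2-bromo-5-hydroxycyclohex-3-ene-1-carboxylate (bromo hydroxy ester) | COC(=O)[C@H]1C[C@@H](O)C=C[C@@H]1Br | intermediate (not isolated)
6 | methyl (5R)-5-hydroxycyclohexa-1,3-diene-1-carboxylate | COC(=O)C1=CC=C[C@H](O)C1 | intermediate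
7 | (R)-2-methylbutanoic acid | CC[C@@H](C)C(=O)O | starting material
8 | (R)-2-methylbutanoic anhydride | CC[C@@H](C)C(=O)OC(=O)[C@H](C)CC | intermediate (not isolated)
9 | methyl (5R)-5-{[(2R)-2-methylbutanoyl]oxy}cyclohexa-1,3-diene-1-carboxylate | COC(=O)C1=CC=C[C@H](OC(=O)[C@H](C)CC)C1 | intermediate
10 | methyl (3R,4R,5R)-3,4-dihydroxy-5-{[(2R)-2-methylbutanoyl]oxy}cyclohex-1-ene-1-carboxylate (O3, O4 cis; O5 trans; the C4 descriptor differs from 12 and 13 only through CIP ranking) | O[C@@H]1[C@H](O)C=C(C(=O)OC)C[C@H]1OC(=O)[C@H](C)CC | intermediate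
11 | methyl (3aR,7R,7aS)-2-methoxy-2-methyl-7-{[(2R)-2-methylbutanoyl]oxy}-3a,6,7,7a-tetrahydro-1,3-benzodioxole-5-carboxylate (cyclic orthoacetate on O3/O4, both epimers at the orthoester carbon) | COC1(C)O[C@@H]2[C@H](O1)C=C(C(=O)OC)C[C@H]2OC(=O)[C@H](C)CC | intermediate (not isolated)
12 | methyl (3R,4S,5R)-3-acetoxy-4-hydroxy-5-{[(2R)-2-methylbutanoyl]oxy}cyclohex-1-ene-1-carboxylate | O[C@@H]1[C@H](OC(C)=O)C=C(C(=O)OC)C[C@H]1OC(=O)[C@H](C)CC | intermediate
13 | methyl (3R,4S,5R)-3-acetoxy-5-{[(2R)-2-methylbutanoyl]oxy}-4-(propanoyloxy)cyclohex-1-ene-1-carboxylate (CNP0403577.1) | CCC(=O)O[C@@H]1[C@H](OC(C)=O)C=C(C(=O)OC)C[C@H]1OC(=O)[C@H](C)CC | target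

Total step count: 8. Longest linear sequence: 8 steps (1 to 13); acid 7 enters at step 5.

Steps most likely to fail

Step 4 (lactone methanolysis with E1cB). What may go wrong: once the lactone is open, substitution of the allylic bromide by methoxide (direct or allylic) may compete with expulsion of bromide from the enolate, and prolonged exposure of the dienol to base may cause dehydration to the arene. Fallback, setting out from 3 and coming back at 9: the nucleophilic base and the allylic bromide are kept apart by changing the order of events. Lactone 3 would be opened first with NaOMe (cat.) in MeOH at 0 °C to methyl (1R,5R)-5-hydroxycyclohex-3-ene-1-carboxylate F1. O5 would be acylated with anhydride 8 (from 7 and DCC; pyridine, DMAP) to methyl (1R,5R)-5-{[(2R)-2-methylbutanoyl]oxy}cyclohex-3-ene-1-carboxylate F2. Wohl–Ziegler bromination (NBS, AIBN, PhCF3) at the unhindered allylic C2 methylene should give methyl (1R,5R)-2-bromo-5-{[(2R)-2-methylbutanoyl]oxy}cyclohex-3-ene-1-carboxylate F3 as C2 epimers. The non-nucleophilic amidine DBU in CH2Cl2 at 0 °C should then effect the E1cB dehydrobromination to 9.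

Step 3 (Wohl–Ziegler bromination). What may go wrong: ionic addition of bromine across C3=C4 or a second bromination may outrun clean allylic substitution. Fallback, setting out from 3 and coming back at 6: allylic C–H oxidation without a radical chain. SeO2 (cat.) with t-BuOOH in CH2Cl2 should react by an ene reaction and 2,3-sigmatropic shift that can only remove hydrogen from C2, since a shift towards C5 would require a bridgehead alkene. This should give (1S,2S,5R)-2-hydroxy-6-oxabicyclo[3.2.1]oct-3-en-7-one F4. Mesylation (MsCl, Et3N, CH2Cl2, 0 °C) would give (1S,2S,5R)-7-oxo-6-oxabicyclo[3.2.1]oct-3-en-2-yl methanesulfonate F5, which under the conditions of step 4 (NaOMe, MeOH) should be opened and lose methanesulfonate by E1cB to give 6.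

Step 7 (orthoester opening). What may go wrong: collapse of the hemi-orthoester with poor regiocontrol, or acid-promoted acetyl shift from O3 to O4, would leave the acetate and the later propanoate interchanged or mixed. Fallback, setting out from 10 and coming back at 12: kinetic monoacetylation governed by sterics in place of stereoelectronic ring opening. With AcCl (1.0 equiv) and 2,4,6-collidine in CH2Cl2 at −78 °C, the allylic O3 hydroxyl, flanked only by the vinylic C2–H, should be acylated ahead of the O4 hydroxyl, which is wedged between two oxygenated carbons and shielded by the branched C5 ester. No new compound is needed.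

Further compounds
F1 | step 4 | methyl (1R,5R)-5-hydroxycyclohex-3-ene-1-carboxylate | COC(=O)[C@H]1C[C@@H](O)C=CC1
F2 | step 4 | methyl (1R,5R)-5-{[(2R)-2-methylbutanoyl]oxy}cyclohex-3-ene-1-carboxylate | COC(=O)[C@H]1C[C@@H](OC(=O)[C@H](C)CC)C=CC1
F3 | step 4 | methyl (1R,5R)-2-bromo-5-{[(2R)-2-methylbutanoyl]oxy}cyclohex-3-ene-1-carboxylate (C2 epimers) | COC(=O)[C@H]1C[C@@H](OC(=O)[C@H](C)CC)C=CC1Br
F4 | step 3 | (1S,2S,5R)-2-hydroxy-6-oxabicyclo[3.2.1]oct-3-en-7-one | O=C1O[C@@H]2C[C@H]1[C@@H](O)C=C2
F5 | step 3 | (1S,2S,5R)-7-oxo-6-oxabicyclo[3.2.1]oct-3-en-2-yl methanesulfonate | O=C1O[C@@H]2C[C@H]1[C@@H](OS(C)(=O)=O)C=C2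
F0 | step 7 | none | none
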